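**Strategy.** Everything rests on drawing both the quaternary C10 methyl and the C9–C11 bond from one temporary cyclopropane fused to ring B across C9–C10. The key step exploits the allylic C8 hydroxyl of ring B, which sits on the face opposite H-5 beside the C9=C10 bond at the ring A/B junction: as its zinc alkoxide it steers a zinc carbenoid onto that face, forming C10–CH2 and C9–CH2 and fixing C10 in one operation. The precursor is the (5S,8R) 8-hydroxy-Δ9(10)-octalin bearing the C4 gem-dimethyl group and a C3 dioxolane. Li/NH3 later cuts C9–CH2, giving the methyl and a C8–C9 enolate that is hydroxymethylated anti to it.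

Key step: step 8

Remark (assumption): drimane numbering is used for all bicyclic compounds. In the conventional drawing (ring A left, C10 above C5) this enantiomer has the C10 methyl to the rear and H-5 and C11 to the front, so faces are named "methyl face" and "H-5 face". Compounds 8 and 9 are racemates whose SMILES show the enantiomer carried on, and the two diastereomeric esters formed in step 6 are assumed separable by chromatography or crystallisation.

Step 1
Reactants: 1 6-methoxy-2-tetralone; 2 iodomethane
Product: 3 6-methoxy-1,1-dimethyl-3,4-dihydronaphthalen-2(1H)-one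
Conditions: NaH (2.2 equiv), MeI (3 equiv), THF, 0 °C → rt
Reagents that add atoms: iodomethane, CI
Why: Double enolate C-alkylation, in which the benzylic C1–H is the most acidic α-position and its enolate is conjugated with the arene, so both methyl groups should enter at C1 and create the future C4 gem-dimethyl carbon.

Step 2
Reactants: 3 6-methoxy-1,1-dimethyl-3,4-dihydronaphthalen-2(1H)-one; 4 ethylene glycol
Product: 5 ethylene ketal of 3 (6'-methoxy-1',1'-dimethyl-3',4'-dihydro-1'H-spiro[1,3-dioxolane-2,2'-naphthalene])
Conditions: HOCH2CH2OH, TsOH·H2O (cat.), benzene, reflux, Dean–Stark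
Reagents that add atoms: ethylene glycol, OCCO
Why: Acid-catalysed ketalisation with azeotropic removal of water masks the future C3 ketone against the later dissolving-metal, hydride and organometallic steps.

Step 3
Reactants: 5 ethylene ketal of 3
Product: 6 1,4-diene 6'-methoxy-1',1'-dimethyl-3',4',5',8'-tetrahydro-1'H-spiro[1,3-dioxolane-2,2'-naphthalene] (enol ether C7=C8–OMe and tetrasubstituted C5=C10 in drimane numbering)
Conditions: Li, NH3(l), THF, t-BuOH, −78 → −33 °C; then MeOH
Reagents that add atoms: none
Why: Birch reduction leaves the methoxy- and alkyl-bearing ring carbons sp2, so the unconjugated diene with the enol ether and the ring-fusion double bond should form, while the non-benzylic dioxolane is inert to the dissolving metal.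

Step 4
Reactants: 6 1,4-diene enol ether
Product: 8 racemic conjugated enone 1',1'-dimethyl-3',4',8',8a'-tetrahydro-1'H-spiro[1,3-dioxolane-2,2'-naphthalen]-6'(7'H)-one (C8 ketone; C9=C10; H at C5), via β,γ-enone 7 (not isolated)
Conditions: (CO2H)2, MeOH/H2O, rt; then NaOMe (0.2 equiv), MeOH, rt
Reagents that add atoms: water, O
Why: Enol ether hydrolysis under acid too mild to open the dioxolane, followed by base-mediated β,γ → α,β alkene isomerisation through the dienolate, whose protonation at C5 creates that stereocentre as a racemate.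

Step 5
Reactants: 8 racemic conjugated enone
Product: 9 racemic cis-allylic alcohol (5S*,8S*), 8-OH and H-5 on the same face, C9=C10 retained
Conditions: NaBH4, CeCl3·7H2O, MeOH, −78 → −20 °C
Reagents that add atoms: none
Why: Luche reduction gives clean 1,2-reduction, and hydride delivery along the axial trajectory of the half-chair enone should give mainly the pseudo-equatorial C8 alcohol, which is cis to H-5.

Step 6
Reactants: 9 racemic cis-allylic alcohol; 10 (S)-2-methoxy-2-phenylacetic acid ((S)-O-methylmandelic acid)
Product: 11 (5S,8R)-allylic (S)-O-methylmandelate, ester oxygen on the face opposite H-5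
Conditions: PPh3, DIAD, THF, 0 °C → rt; then SiO2 chromatography (or crystallisation) to remove the diastereomeric (5R,8S)-ester that arises from the other enantiomer of 9
Reagents that add atoms: (S)-2-methoxy-2-phenylacetic acid, CO[C@H](C(=O)O)c1ccccc1
Why: Mitsunobu reaction, in which SN2 displacement of the activated allylic oxygen inverts C8 to the pseudo-axial ester anti to H-5, while the enantiopure acyl group turns the two enantiomers of 9 into diastereomers, so the wanted (5S,8R)-ester can be separated from the (5R,8S)-ester.

Step 7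
Reactants: 11 (5S,8R)-allylic (S)-O-methylmandelate
Product: 12 (5S,8R)-3,3-ethylenedioxy-4,4-dimethyl-Δ9(10)-octalin-8-ol (8-OH on the face opposite H-5)
Conditions: K2CO3, MeOH, rt
Reagents that add atoms: none
Why: Base-catalysed transesterification cleaves the acyl C–O bond only, so the C8 configuration installed in step 6 is retained.

Step 8
Reactants: 12 (5S,8R)-allylic alcohol; 13 diiodomethane
Product: 15 (5S,8R,9S,10S)-9,10-methano alcohol (cyclopropane CH2 across C9–C10 on the face of the 8-OH; anti to H-5), via ethylzinc alkoxide 14 (not isolated)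
Conditions: Et2Zn (4 equiv), CH2Cl2, 0 °C; then CH2I2 (6 equiv), 0 °C → rt
Reagents that add atoms: diiodomethane, ICI
Why: Et2Zn turns the hydroxyl into the zinc alkoxide and, with CH2I2, into an iodomethylzinc carbenoid that is held at the alkoxide oxygen and transfers CH2 to C9=C10 through a concerted butterfly-type transition state. The closest known reaction type is the hydroxyl-directed Simmons–Smith cyclopropanation of cyclic allylic alcohols in its Et2Zn/CH2I2 variant. The three-membered ring closes by a concerted [2+1] methylene transfer in which C10–CH2 and C9–CH2 form together and syn to each other. Both new stereocentres, C10 and C9, are controlled by the C8 oxygen, because only the alkene face that the zinc-bound carbenoid can reach is attacked, so the CH2 lands on the hydroxyl face, opposite H-5. The step needs attack on the more hindered face, the one that also carries the axial C4 methyl, and the pseudo-axial 8-hydroxyl secures this by accelerating the directed pathway over any undirected one; C9=C10 is the only alkene, so chemoselectivity is not at stake.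

Step 9
Reactants: 15 9,10-methano alcohol
Product: 16 (5S,9S,10S)-9,10-methano-8-ketone (cyclopropyl ketone)
Conditions: Pr4N[RuO4] (5 mol %), N-methylmorpholine N-oxide, 4 Å MS, CH2Cl2, rt
Reagents that add atoms: none
Why: Ley–Griffith oxidation converts the secondary cyclopropyl carbinol into the ketone under neutral conditions that leave the dioxolane and the cyclopropane untouched.

Step 10
Reactants: 16 cyclopropyl ketone; 17 formaldehyde (monomer, from cracked paraformaldehyde)
Product: 19 (5S,9S,10R)-β-hydroxy ketone (trans-decalin; C8 ketone; C9–CH2OH on the H-5 face; C10 methyl on the opposite face), via lithium C8–C9 enolate 18 (not isolated)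
Conditions: Li (2.2 equiv), t-BuOH (1.0 equiv), NH3(l)/THF, −78 °C; isoprene; NH3 off, THF; CH2O (g), −78 °C; aq. NH4Cl
Reagents that add atoms: formaldehyde, C=O
Why: Dissolving-metal reductive cleavage of a cyclopropyl ketone with aldol trapping of the enolate: the ketyl opens the strained C9–CH2 bond, the one aligned with the carbonyl π system, so the CH2 becomes the C10 methyl and the enolate arises regiospecifically at C8–C9, where formaldehyde adds axially on the face anti to the adjacent axial methyl and thereby sets C9.

Step 11
Reactants: 19 β-hydroxy ketone; 20 tert-butyldimethylsilyl chloride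
Product: 21 (5S,9S,10R)-tert-butyldimethylsilyl ether of 19
Conditions: TBSCl, imidazole, DMF, 0 °C → rt
Reagents that add atoms: tert-butyldimethylsilyl chloride, CC(C)(C)[Si](C)(C)Cl
Why: Silylation of the primary alcohol under weakly basic conditions blocks retro-aldol cleavage and dehydration of the β-hydroxy ketone without disturbing the epimerisable C9.

Step 12
Reactants: 21 silyl ether; 22 N-(5-chloropyridin-2-yl)-1,1,1-trifluoro-N-(trifluoromethylsulfonyl)methanesulfonamide (Comins' reagent)
Product: 24 (5S,9S,10R)-C7=C8 enol triflate, via lithium C7–C8 enolate 23 (not isolated)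
Conditions: LiN(i-Pr)2 (1.1 equiv), THF, −78 °C; then 22, −78 → −20 °C; aq. NH4Cl
Reagents that add atoms: N-(5-chloropyridin-2-yl)-1,1,1-trifluoro-N-(trifluoromethylsulfonyl)methanesulfonamide, O=S(=O)(N(c1ccc(Cl)cn1)S(=O)(=O)C(F)(F)F)C(F)(F)F
Why: Kinetic enolisation and O-sulfonylation, in which the hindered amide base removes a C7 methylene proton much faster than the tertiary C9–H shielded by the quaternary C10 and the silyloxymethyl group, so the C7=C8 enol triflate forms and C9 is neither epimerised nor eliminated.

Step 13
Reactants: 24 enol triflate; 25 methylmagnesium bromide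
Product: 26 (5S,9S,10R)-11-(tert-butyldimethylsilyloxy)-3,3-ethylenedioxydrim-7-ene
Conditions: MeMgBr (1.5 equiv), Fe(acac)3 (5 mol %), THF/NMP, −30 → 0 °C
Reagents that add atoms: methylmagnesium bromide, C[Mg]Br
Why: Iron-catalysed Kumada-type cross-coupling of an alkenyl triflate with a methyl Grignard reagent replaces the triflate by CH3 without moving the C7=C8 double bond, and ketal and silyl ether tolerate the conditions.

Step 14
Reactants: 26 silyl ether ketal
Product: 27 (5S,9S,10R)-11-hydroxydrim-7-en-3-one
Conditions: 2 M aq. HCl, THF, rt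
Reagents that add atoms: water, O
Why: Acid hydrolysis removes the dioxolane and the primary silyl ether in one operation, mildly enough that the trisubstituted C7=C8 alkene should not migrate, and the released ketone has no epimerisable α-stereocentre because C4 is quaternary.

Step 15
Reactants: 27 keto alcohol; 28 umbelliferone (7-hydroxycoumarin)
Product: 29 target, 7-{[(1S,4aS,8aR)-2,5,5,8a-tetramethyl-6-oxo-1,4,4a,5,6,7,8,8a-octahydronaphthalen-1-yl]methoxy}-2H-chromen-2-one
Conditions: PPh3, DIAD, THF, 0 °C → rt
Reagents that add atoms: umbelliferone, O=c1ccc2ccc(O)cc2o1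
Why: Mitsunobu etherification, in which the acidic coumarin 7-hydroxyl displaces the activated primary C11 oxygen by SN2 at a CH2 carbon, so no stereocentre is involved and the C3 ketone is a spectator.

**Compound list**

1 | 6-methoxy-2-tetralone | COc1ccc2c(c1)CCC(=O)C2 | starting material
2 | iodomethane | CI | starting material
3 | 6-methoxy-1,1-dimethyl-3,4-dihydronaphthalen-2(1H)-one | COc1ccc2c(c1)CCC(=O)C2(C)C | intermediate
4 | ethylene glycol | OCCO | starting material
5 | 6'-methoxy-1',1'-dimethyl-3',4'-dihydro-1'H-spiro[1,3-dioxolane-2,2'-naphthalene] | COc1ccc2c(c1)CCC1(OCCO1)C2(C)C | intermediate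
6 | 6'-methoxy-1',1'-dimethyl-3',4',5',8'-tetrahydro-1'H-spiro[1,3-dioxolane-2,2'-naphthalene] | COC1=CCC2=C(C1)CCC1(OCCO1)C2(C)C | intermediate
7 | β,γ-enone, 1',1'-dimethyl-3',4',7',8'-tetrahydro-1'H-spiro[1,3-dioxolane-2,2'-naphthalen]-6'(5'H)-one (C8 ketone, C5=C10) | O=C1CCC2=C(C1)CCC1(OCCO1)C2(C)C | intermediate
8 | racemic conjugated enone (C8 ketone, C9=C10, H at C5; (5S)-enantiomer drawn) | O=C1CC[C@@H]2C(C)(C)C3(OCCO3)CCC2=C1 | intermediate
9 | racemic cis-allylic alcohol (5S*,8S*), 8-OH cis to H-5 ((5S,8S)-enantiomer drawn) | O[C@H]1CC[C@@H]2C(C)(C)C3(OCCO3)CCC2=C1 | intermediate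
10 | (S)-2-methoxy-2-phenylacetic acid | CO[C@H](C(=O)O)c1ccccc1 | starting material
11 | (5S,8R)-3,3-ethylenedioxy-4,4-dimethyl-Δ9(10)-octalin-8-yl (S)-2-methoxy-2-phenylacetate | CO[C@@H](c1ccccc1)C(=O)O[C@@H]1CC[C@@H]2C(C)(C)C3(OCCO3)CCC2=C1 | intermediate
12 | (5S,8R)-3,3-ethylenedioxy-4,4-dimethyl-Δ9(10)-octalin-8-ol (8-OH anti to H-5) | O[C@@H]1CC[C@@H]2C(C)(C)C3(OCCO3)CCC2=C1 | intermediate
13 | diiodomethane | ICI | starting material
14 | ethylzinc alkoxide of 12 | CC[Zn]O[C@@H]1CC[C@@H]2C(C)(C)C3(OCCO3)CCC2=C1 | intermediate
15 | (5S,8R,9S,10S)-3,3-ethylenedioxy-4,4-dimethyl-9,10-methanodecalin-8-ol (CH2 and OH on the same face, anti to H-5) | O[C@@H]1CC[C@@H]2C(C)(C)C3(OCCO3)CC[C@]24C[C@H]14 | intermediate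
16 | (5S,9S,10S)-3,3-ethylenedioxy-4,4-dimethyl-9,10-methanodecalin-8-one | O=C1CC[C@@H]2C(C)(C)C3(OCCO3)CC[C@]24C[C@H]14 | intermediate
17 | formaldehyde | C=O | starting material
18 | lithium C8–C9 enolate (5S,10R) with the C10 methyl anti to H-5 | C1C[C@@H]2C(C)(C)C3(OCCO3)CC[C@@]2(C)C=C1O[Li] | intermediate
19 | (5S,9S,10R)-3,3-ethylenedioxy-9-(hydroxymethyl)-4,4,10-trimethyl-trans-decalin-8-one (CH2OH on the H-5 face) | O=C1CC[C@@H]2C(C)(C)C3(OCCO3)CC[C@@]2(C)[C@H]1CO | intermediate
20 | tert-butyldimethylsilyl chloride | CC(C)(C)[Si](C)(C)Cl | starting material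
21 | tert-butyldimethylsilyl ether of 19 | O=C1CC[C@@H]2C(C)(C)C3(OCCO3)CC[C@@]2(C)[C@H]1CO[Si](C)(C)C(C)(C)C | intermediate
22 | N-(5-chloropyridin-2-yl)-1,1,1-trifluoro-N-(trifluoromethylsulfonyl)methanesulfonamide | O=S(=O)(N(c1ccc(Cl)cn1)S(=O)(=O)C(F)(F)F)C(F)(F)F | starting material
23 | lithium C7–C8 enolate of 21 | [Li]OC1=CC[C@@H]2C(C)(C)C3(OCCO3)CC[C@@]2(C)[C@H]1CO[Si](C)(C)C(C)(C)C | intermediate
24 | (5S,9S,10R)-C7=C8 enol triflate of 21 | O=S(=O)(OC1=CC[C@@H]2C(C)(C)C3(OCCO3)CC[C@@]2(C)[C@H]1CO[Si](C)(C)C(C)(C)C)C(F)(F)F | intermediate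
25 | methylmagnesium bromide | C[Mg]Br | starting material
26 | (5S,9S,10R)-11-(tert-butyldimethylsilyloxy)-3,3-ethylenedioxydrim-7-ene | CC1=CC[C@@H]2C(C)(C)C3(OCCO3)CC[C@@]2(C)[C@H]1CO[Si](C)(C)C(C)(C)C | intermediate
27 | (5S,9S,10R)-11-hydroxydrim-7-en-3-one | CC1=CC[C@@H]2C(C)(C)C(=O)CC[C@@]2(C)[C@H]1CO | intermediate
28 | umbelliferone | O=c1ccc2ccc(O)cc2o1 | starting material
29 | 7-{[(1S,4aS,8aR)-2,5,5,8a-tetramethyl-6-oxo-1,4,4a,5,6,7,8,8a-octahydronaphthalen-1-yl]methoxy}-2H-chromen-2-one | CC1=CC[C@@H]2C(C)(C)C(=O)CC[C@@]2(C)[C@H]1COc1ccc2ccc(=O)oc2c1 | target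

**Count.** Total: 15 steps. Longest linear sequence: 15 steps (1 → 29).

**Steps most likely to fail**

Step 8 (key step). Methylene transfer must occur on the face that also carries the axial C4 methyl. If it is slow, O-methylation of the zinc alkoxide, erosion of the dioxolane by zinc Lewis acids or undirected attack from the H-5 face may compete. The fallback replaces coordination by a covalent tether and sets out from 12. Acylation with the p-toluenesulfonylhydrazone of glyoxylic acid chloride (PhNMe2, CH2Cl2, 0 °C) should give the glyoxylate tosylhydrazone ester F1, which with Et3N loses sulfinate to give the diazoacetate F2. Rh2(OAc)4-catalysed intramolecular cyclopropanation, in which the short tether can reach C9=C10 only from the face of the C8 oxygen, should give the cyclopropane-fused γ-lactone F3. LiAlH4 reduction to the diol F4, double Swern oxidation to the keto aldehyde F5 and Tsuji–Wilkinson decarbonylation with stoichiometric RhCl(PPh3)3 would rejoin the route at 16.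

Step 10. The enolate may be protonated instead of forming the C–C bond (proton transfer from residual ammonia or from oligomerising formaldehyde), the carbonyl may be over-reduced, or retro-aldol cleavage and dehydration may occur on work-up. The fallback decouples reduction and aldol and sets out from 16. The same Li/NH3 cleavage is quenched, after removal of ammonia, with TMSCl/Et3N to give the isolable trimethylsilyl enol ether F6, which preserves the C8–C9 regiochemistry. A Mukaiyama aldol with aqueous formaldehyde catalysed by Yb(OTf)3 in THF at 0 °C should then give 19, with the same approach anti to the C10 methyl.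

Step 6. The activated allylic alcohol may eliminate to a diene, or the two diastereomeric esters may fail to separate. The fallback is an enzymatic kinetic resolution before the inversion and sets out from racemic 9. Acylation with vinyl acetate and immobilised Candida antarctica lipase B should, by the empirical rule for secondary alcohols (alkene side as the large group), convert the (8R)-enantiomer into the (5R,8R)-acetate F7 and leave (5S,8S)-9. Mitsunobu inversion of the recovered alcohol with 4-nitrobenzoic acid (PPh3, DIAD) to the (5S,8R)-4-nitrobenzoate F8 and methanolysis (K2CO3, MeOH) return to the route at 12.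

**Further compounds**

F1 | step 8 | glyoxylate p-toluenesulfonylhydrazone ester of 12 | Cc1ccc(cc1)S(=O)(=O)NN=CC(=O)O[C@@H]1CC[C@@H]2C(C)(C)C3(OCCO3)CCC2=C1
F2 | step 8 | diazoacetate of 12 | [N-]=[N+]=CC(=O)O[C@@H]1CC[C@@H]2C(C)(C)C3(OCCO3)CCC2=C1
F3 | step 8 | cyclopropane-fused γ-lactone (carboxyl carbon on the cyclopropane, bound to the C8 oxygen) | O1[C@@H]2CC[C@@H]3C(C)(C)C4(OCCO4)CC[C@]35[C@H](C1=O)[C@H]25
F4 | step 8 | diol (8-OH and cyclopropyl-CH2OH) | O[C@@H]1CC[C@@H]2C(C)(C)C3(OCCO3)CC[C@]24[C@H](CO)[C@H]14
F5 | step 8 | keto aldehyde (C8 ketone, cyclopropanecarbaldehyde) | O=C1CC[C@@H]2C(C)(C)C3(OCCO3)CC[C@]24[C@H](C=O)[C@H]14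
F6 | step 10 | trimethylsilyl C8–C9 enol ether | C1C[C@@H]2C(C)(C)C3(OCCO3)CC[C@@]2(C)C=C1O[Si](C)(C)C
F7 | step 6 | (5R,8R)-acetate of the unwanted enantiomer of 9 | CC(=O)O[C@@H]1CC[C@H]2C(C)(C)C3(OCCO3)CCC2=C1
F8 | step 6 | (5S,8R)-4-nitrobenzoate of 12 | O=C(O[C@@H]1CC[C@@H]2C(C)(C)C3(OCCO3)CCC2=C1)c1ccc(cc1)[N+](=O)[O-]
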